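## The problem

Compound 13 is 3,5,8,3',5'-pentahydroxy-7,4'-dimethoxyflavone, a flat, achiral flavonol. There is no stereocenter to set, so no question of stereocontrol arises; the whole difficulty lies in placing and differentiating nine oxygen atoms on a C15 skeleton. Ring A carries oxygen at C5, C7 and C8 and a single hydrogen at C6, ring C carries the 3-hydroxyl, and ring B has a symmetric 3',5'-dihydroxy-4'-methoxy pattern. Two methyl ethers (O7 and O4') therefore stand among five free hydroxyls and cannot be introduced by late selective methylation. The 5,8-dihydroxy pair is a para-hydroquinone that air-oxidises to the flavone-5,8-quinone, especially in base. Strong hot acid can open ring C of a 5,7,8-trioxygenated flavone and reclose it to the 5,6,7-isomer (Wessely–Moser rearrangement), so O8 should be exposed late and handled gently. The enabling feature is the chain C2–C3–C4–C4a–C5–C6–C7–C8–C8a, which carries oxygen on the alternate carbons C2, C4, C5, C7 and C8a, as a polyketide does. A 4-methoxy-2-pyrone can hold C5, C7 and C8a of this chain in masked form, with the O7 methyl already in place. A C4a–C8a Claisen fold then gives a 2,6-dihydroxy-4-methoxyphenyl ketone with two equivalent hydroxyls, so O1–C2 closure can give only one flavone; O3 and O8, which lie outside the polyketide pattern, must be supplied separately.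

## Retrosynthesis

**13 from 12.** The three O–CH2Ph bonds on O3, O3' and O5' are cut last, leading back to tribenzyl ether 12. Benzyl is preferred to methyl, acyl or silyl because hydrogenolysis is neutral and leaves both methyl ethers alone. Benzyl ethers should also survive the amide bases, methoxide, brief dilute acid and cold alkaline persulfate used earlier. The skeleton is not simplified, but the oxidation-prone oxygens of rings B and C stay capped until the end. The forward step must cleave three benzyl ethers without reducing the C2–C3 double bond, and the hydroquinone must be handled without air.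

**12 from 10.** The C8–O bond is cut, leading to the 5-hydroxyflavone 10 with free C6 and C8 positions. The forward reaction is an Elbs persulfate oxidation through the aryl sulfate 11, which is directed para to the only free phenol and so to C8. The neighbouring option, carrying O8 through the fold on a 3-oxygenated pyrone, would make the two hydroxyls of the folded intermediate non-equivalent and give 5,7,8/5,6,7 mixtures. Electrophilic halogenation of a free 5-hydroxyflavone tends to go ortho, to C6. The precursor 10 loses one oxygen and gains a symmetry-derived origin. The forward step needs para selectivity and tolerance of benzyl ethers.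

**10 from 7.** This is the key disconnection: O1–C2 and C4a–C8a are cut together. Opening ring C gives the 2,6-dihydroxy-4-methoxyphenyl diketone 9. Unfolding ring A by a retro-Claisen cut gives the open-chain enoate 8, which is the methanolysis product of the 4-methoxy-2-pyrone 7. The alternatives are less attractive for this target. A Baker–Venkataraman or Allan–Robinson approach from a preformed phloroacetophenone needs selective mono-methylation of a phloroglucinol and separate omega-oxygenation. An Algar–Flynn–Oyamada oxidation of a 6'-oxygenated chalcone tends to give aurones instead of flavonols. In 7 the O7 methyl, the O3 benzyl and the whole carbon chain are already in place, and no benzene ring A has to be bought or differentiated. The forward step must give the Claisen fold and not an aldol fold, and must close the pyranone in a single sense.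

**7 from 6 and 3.** The C2–C3 bond is cut, giving ketone 6 and the aroyl donor 3. The forward reaction is aroylation of the 1,3-dianion of 6 at its outer, benzyloxy-bearing carbon. The neighbouring C3–C4 cut would require the lithiated pyrone to acylate a preformed aroyl(benzyloxy)acetate, which would simply be deprotonated. An N-methoxy-N-methylamide is chosen as donor because its tetrahedral adduct persists until the quench, so no acidic product is released to consume dianion. Both precursors are small and non-polycarbonyl.

**6 from 4 and 5.** The C4–C4a bond is cut, giving commercial 4-methoxy-6-methyl-2H-pyran-2-one 4 and methyl 2-(benzyloxy)acetate 5. The forward reaction is a crossed Claisen condensation of the 6-methyl carbanion of 4 with the alpha-alkoxy ester. This places O3 on the chain from the start, so no oxidation at C3 is ever needed.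

**3 from 2 from 1.** The amide C–N bond and the three benzyl C–O bonds are cut, leading to commercial 3,5-dihydroxy-4-methoxybenzoic acid 1. Exhaustive benzylation gives benzyl ester 2, and direct aminolysis gives 3. The symmetric ring B needs no regiocontrol.

## Roads not taken

**Alternative 1:** One-carbon insertion into a benzofuran. The cut removes C3 from ring C (C2–C3 and C3–C4), leading back to the 2-aryl-3-silyloxybenzofuran A1, which carries all ring A oxygens including O8 as ethers.
- Forward key step: dibromocarbene (CHBr3, KOtBu) adds to the enol-ether double bond of the furan, and the dibromocyclopropane opens with loss of bromide and silyl to give 3-bromoflavone A2.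
- Merits: O8 is present from the start, so no persulfate oxidation is needed; in this respect the road is better than the chosen one. The ring expansion of silyl enol ethers and heteroaromatic five-membered rings by dihalocarbenes is an established reaction type.
- Weak points: C3 arrives as bromine, not oxygen, and exchanging a hindered vinylogous acyl bromide for hydroxyl costs further steps. A1 requires a fully differentiated 1,2,3,5-tetraoxygenated benzene and an oxidation-prone 2-arylbenzofuranone stage. Dibromocarbene under strongly basic conditions can also insert into the benzylic C–H bonds of four benzyl ethers.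
- Comparison: the chosen plan has O3 built in from benzyloxyacetate, a much shorter assembly from three cheap pieces, and regiochemistry fixed by symmetry. It pays for this with one partial-conversion oxidation.

**Alternative 2:** Quinone oxidation state at ring A. The cut is O1–C8a, leading to the acylhydroquinone A3 (5,8-dihydroxy, 7- and 8a-methoxy, with the benzyloxy diketone side chain).
- Forward key step: Ag2O oxidises A3 to the acylquinone, whose diketone enol oxygen adds to C8a and expels methoxide, giving flavone-5,8-quinone A4.
- Merits: both O3 and O8 are in place with certainty, and the final hydrogenation would reduce the quinone and remove the benzyl groups in one operation. On the security of O8 and on the end game this road is genuinely better.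
- Weak points: A3 is a pentasubstituted benzene with four differentiated oxygens and a di-ortho-substituted aryl diketone, and it is long to make. 2-Acylquinones are aggressive Michael acceptors that hydrate and dimerise. Ag2O may also oxidise the enolisable alpha-benzyloxy diketone.
- Comparison: the chosen plan is clearly shorter, and its fold belongs to a reaction class with direct precedent. Its weaker point is the late oxidation at C8, which is a known, para-selective reaction.

**Alternative 3:** Carbene benzannulation of ring A. The cut removes C5–C6, C7–C8 and C8–C8a, leading to the pentacarbonylchromium methoxycarbene A5 on a preformed 2-aryl-3-benzyloxy-4-pyranone, to methoxyacetylene A6 and to one CO ligand.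
- Forward key step: a Dötz benzannulation gives 8-hydroxy-5,7-dimethoxyflavone A7.
- Merits: highly convergent; ring A is formed in one step with a free, differentiated 8-hydroxyl, and the terminal alkyne should place its methoxy group next to the CO-derived carbon as required. On convergence this road is better.
- Weak points: the C4 carbonyl next to the carbene carbon can chelate chromium and deaden the complex, and the alkenyl partner is an electron-poor vinylogous ester. Making A5 needs a 3-metallated 4-pyranone and stoichiometric Cr(CO)6. A6 is a volatile, unstable ynol ether, and electron-rich alkynes often divert to cyclobutenones. A7 still needs selective 5-O-demethylation beside two methyl ethers that must stay.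
- Comparison: the chosen plan relies on two precedented ionic steps and cheap, stable materials. It accepts a linear end game in exchange.

Key step: step 5

Remark on the chemistry: compounds 7, 8 and 9 are drawn and named as single chelated enol tautomers; they will exist as keto–enol mixtures, which affects no step.

## Route

Step 1
Reactants: 1 3,5-dihydroxy-4-methoxybenzoic acid
Product: 2 benzyl 3,5-bis(benzyloxy)-4-methoxybenzoate
Conditions: BnBr (3.3 equiv), K2CO3, DMF, 60 °C
Reagents that add atoms: benzyl bromide, BrCc1ccccc1
Why: Williamson etherification of both phenols and O-alkylation of the carboxylate in one operation; the hindered 4-methoxy group is untouched and the benzyl ester is the acyl donor for step 2.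

Step 2
Reactants: 2 benzyl 3,5-bis(benzyloxy)-4-methoxybenzoate
Product: 3 3,5-bis(benzyloxy)-N,4-dimethoxy-N-methylbenzamide
Conditions: MeNH(OMe)·HCl, iPrMgCl, THF, −20 to 0 °C
Reagents that add atoms: N,O-dimethylhydroxylamine hydrochloride, CNOC.Cl
Why: Direct aminolysis of an ester by the chloromagnesium amide of N,O-dimethylhydroxylamine formed in the flask, the standard ester-to-Weinreb-amide conversion; aryl benzyl ethers are inert to it.

Step 3
Reactants: 4 4-methoxy-6-methyl-2H-pyran-2-one; 5 methyl 2-(benzyloxy)acetate
Product: 6 6-[3-(benzyloxy)-2-oxopropyl]-4-methoxy-2H-pyran-2-one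
Conditions: 4 (2.1 equiv), LiN(iPr)2 (2.1 equiv), THF, −78 °C; then 5 (1 equiv), −78 to −20 °C; then 1 M HCl
Reagents that add atoms: none
Why: The amide base removes a proton of the 6-methyl group to give the vinylogous ester enolate, which undergoes a crossed Claisen condensation with the activated alpha-alkoxy ester. Because 6 is more acidic than 4, the second equivalent of lithiated 4 serves as the base and is recovered as 4, so enolisable 5 never meets free amide base.

Step 4
Reactants: 6 6-[3-(benzyloxy)-2-oxopropyl]-4-methoxy-2H-pyran-2-one; 3 3,5-bis(benzyloxy)-N,4-dimethoxy-N-methylbenzamide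
Product: 7 6-[(3E)-3-(benzyloxy)-4-[3,5-bis(benzyloxy)-4-methoxyphenyl]-4-hydroxy-2-oxobut-3-en-1-yl]-4-methoxy-2H-pyran-2-one
Conditions: 6, LiN(iPr)2 (2.1 equiv), THF, −78 to −30 °C; then 3 (1 equiv), −78 to 0 °C; then 1 M HCl
Reagents that add atoms: none
Why: Two equivalents of base give the 1,3-dianion of the vinylogous beta-keto ester, which reacts at its last-formed, more basic carbanion (the benzyloxy-bearing carbon), as beta-dicarbonyl dianions do. The N-methoxy-N-methylamide forms a stable chelated tetrahedral adduct, so no acidic product is released before the quench and over-acylation is excluded.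

Step 5
Reactants: 7 6-[(3E)-3-(benzyloxy)-4-[3,5-bis(benzyloxy)-4-methoxyphenyl]-4-hydroxy-2-oxobut-3-en-1-yl]-4-methoxy-2H-pyran-2-one
Product: 10 3-(benzyloxy)-2-[3,5-bis(benzyloxy)-4-methoxyphenyl]-5-hydroxy-7-methoxy-4H-chromen-4-one, via ring-opened methyl enoate 8 (not isolated), via acylphloroglucinol diketone 9 (not isolated)
Conditions: Mg(OMe)2 (6 equiv), MeOH, reflux; then 3 M HCl, MeOH, 60 °C
Reagents that add atoms: none
Why: Mg(OMe)2 converts the beta-diketone of 7 into its magnesium chelate and delivers methoxide to the lactone carbonyl, opening the pyrone to the (2E)-3-methoxy-enoate 8, in which the ester and the chain are cis on the enol-ether double bond. The C4a carbanion, flanked by the C4 and C5 carbonyls, attacks the ester carbon C8a in a 6-exo-trig Claisen (Dieckmann-type) condensation; methoxide is expelled and enolisation makes ring A aromatic, giving the 2,6-dihydroxy-4-methoxyphenyl diketone 9. The closest known reaction is the base-induced rearrangement of 6-acylmethyl-4-methoxy-2-pyrones to acylphloroglucinol monomethyl ethers, here run on a substrate with one further chelated carbonyl. On acidification one of the two equivalent ortho hydroxyls adds to the C2 carbonyl (6-exo-trig) and the hemiketal loses water, the standard cyclodehydration of 2-hydroxyaryl 1,3-diketones, closing ring C. No stereocenter is formed. The step needs the Claisen fold to win over aldol folds: C8 is a vinylic enol-ether carbon and cannot act as the carbanion of an orsellinate-type aldol, the C2 and C4 carbonyls that could accept a C6 carbanion are tied up as a magnesium enolate and shielded by the C3 benzyloxy group, and C4a is the most acidic carbon with the ester as the only unenolised acceptor within six-ring reach. The single sense of pyranone closure follows from the symmetry of ring A in 9 about the C4a–C7 axis, and the benzyl ethers should tolerate methoxide and brief dilute acid.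

Step 6
Reactants: 10 3-(benzyloxy)-2-[3,5-bis(benzyloxy)-4-methoxyphenyl]-5-hydroxy-7-methoxy-4H-chromen-4-one
Product: 12 3-(benzyloxy)-2-[3,5-bis(benzyloxy)-4-methoxyphenyl]-5,8-dihydroxy-7-methoxy-4H-chromen-4-one, via potassium 8-sulfate 11 (not isolated)
Conditions: K2S2O8, aq. KOH, pyridine, 0 °C to rt; then aq. HCl, 80 °C, under argon
Reagents that add atoms: potassium peroxodisulfate, [K+].[K+].[O-]S(=O)(=O)OOS(=O)(=O)[O-]
Why: Elbs persulfate oxidation: C8, para to the 5-phenolate, attacks a peroxide oxygen of peroxodisulfate to give aryl sulfate 11, which is protected against further oxidation, and short acid hydrolysis then frees the phenol. The 5-hydroxyl is the only phenol in 10, so para attack at C8 is the only directed pathway, and pyridine keeps the lipophilic substrate in solution.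

Step 7
Reactants: 12 3-(benzyloxy)-2-[3,5-bis(benzyloxy)-4-methoxyphenyl]-5,8-dihydroxy-7-methoxy-4H-chromen-4-one
Product: 13 3,5,8-trihydroxy-2-(3,5-dihydroxy-4-methoxyphenyl)-7-methoxy-4H-chromen-4-one
Conditions: H2 (1 atm), Pd/C, THF–MeOH, rt; filtration and concentration under argon
Reagents that add atoms: none
Why: Hydrogenolysis of the two aryl benzyl ethers and the enol benzyl ether over Pd/C; methyl ethers and the flavonol double bond should be stable under these mild conditions, and air is excluded to protect the hydroquinone.

## Compound list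

1 | 3,5-dihydroxy-4-methoxybenzoic acid | COc1c(O)cc(C(=O)O)cc1O | starting material
2 | benzyl 3,5-bis(benzyloxy)-4-methoxybenzoate | COc1c(OCc2ccccc2)cc(C(=O)OCc2ccccc2)cc1OCc1ccccc1 | intermediate
3 | 3,5-bis(benzyloxy)-N,4-dimethoxy-N-methylbenzamide | CON(C)C(=O)c1cc(OCc2ccccc2)c(OC)c(OCc2ccccc2)c1 | intermediate
4 | 4-methoxy-6-methyl-2H-pyran-2-one | COc1cc(C)oc(=O)c1 | starting material
5 | methyl 2-(benzyloxy)acetate | COC(=O)COCc1ccccc1 | starting material
6 | 6-[3-(benzyloxy)-2-oxopropyl]-4-methoxy-2H-pyran-2-one | COc1cc(CC(=O)COCc2ccccc2)oc(=O)c1 | intermediate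
7 | 6-[(3E)-3-(benzyloxy)-4-[3,5-bis(benzyloxy)-4-methoxyphenyl]-4-hydroxy-2-oxobut-3-en-1-yl]-4-methoxy-2H-pyran-2-one | COc1cc(CC(=O)/C(OCc2ccccc2)=C(\O)c2cc(OCc3ccccc3)c(OC)c(OCc3ccccc3)c2)oc(=O)c1 | intermediate
8 | methyl (2E,8E)-8-(benzyloxy)-9-[3,5-bis(benzyloxy)-4-methoxyphenyl]-9-hydroxy-3-methoxy-5,7-dioxonona-2,8-dienoate | COC(=O)/C=C(/OC)CC(=O)CC(=O)/C(OCc1ccccc1)=C(\O)c1cc(OCc2ccccc2)c(OC)c(OCc2ccccc2)c1 | intermediate
9 | (2E)-2-(benzyloxy)-3-[3,5-bis(benzyloxy)-4-methoxyphenyl]-1-(2,6-dihydroxy-4-methoxyphenyl)-3-hydroxyprop-2-en-1-one | COc1cc(O)c(C(=O)/C(OCc2ccccc2)=C(\O)c2cc(OCc3ccccc3)c(OC)c(OCc3ccccc3)c2)c(O)c1 | intermediate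
10 | 3-(benzyloxy)-2-[3,5-bis(benzyloxy)-4-methoxyphenyl]-5-hydroxy-7-methoxy-4H-chromen-4-one | COc1cc(O)c2c(=O)c(OCc3ccccc3)c(-c3cc(OCc4ccccc4)c(OC)c(OCc4ccccc4)c3)oc2c1 | intermediate
11 | potassium 3-(benzyloxy)-2-[3,5-bis(benzyloxy)-4-methoxyphenyl]-5-hydroxy-7-methoxy-4-oxo-4H-chromen-8-yl sulfate | COc1cc(O)c2c(=O)c(OCc3ccccc3)c(-c3cc(OCc4ccccc4)c(OC)c(OCc4ccccc4)c3)oc2c1OS(=O)(=O)[O-].[K+] | intermediate
12 | 3-(benzyloxy)-2-[3,5-bis(benzyloxy)-4-methoxyphenyl]-5,8-dihydroxy-7-methoxy-4H-chromen-4-one | COc1cc(O)c2c(=O)c(OCc3ccccc3)c(-c3cc(OCc4ccccc4)c(OC)c(OCc4ccccc4)c3)oc2c1O | intermediate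
13 | 3,5,8-trihydroxy-2-(3,5-dihydroxy-4-methoxyphenyl)-7-methoxy-4H-chromen-4-one | COc1cc(O)c2c(=O)c(O)c(-c3cc(O)c(OC)c(O)c3)oc2c1O | target

## Step count and risks

Total: 7 steps. Longest linear sequence: 6 steps (steps 1, 2, 4, 5, 6, 7, from 1 to 13); the pyrone branch (steps 3 to 7) is 5 steps.

**Step 5 (key step).** The fold may take another course, because 7 carries one more carbonyl pair than the precedented 6-acylmethyl pyrones. Possible diversions are aldol closure of the C6 carbanion onto the C2 or C4 carbonyl, retro-Claisen loss of the aroyl group by methoxide, and incomplete Claisen closure followed on acidification by dehydration of the 2,4,5-triketone to a 4-pyranone.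

Fallback: the fold is moved one stage earlier, onto the exact precedented substrate class, and the aroyl unit is attached afterwards. Setting out from 6, Mg(OMe)2 in refluxing MeOH should rearrange it to 2-(benzyloxy)-1-(2,6-dihydroxy-4-methoxyphenyl)ethan-1-one F1. Ester 2 is saponified (KOH, aq. THF–MeOH) to 3,5-bis(benzyloxy)-4-methoxybenzoic acid F2, which (COCl)2 with catalytic DMF converts into 3,5-bis(benzyloxy)-4-methoxybenzoyl chloride F3. The lithium polyanion of F1 (LiN(SiMe3)2, 4 equiv, THF, −78 °C) is C-aroylated with F3 to give diketone 9, now isolated. Warming 9 with HCl in MeOH closes ring C, and the route is rejoined at 10. This path also bypasses step 4.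

**Step 4.** Acylation may be incomplete or misdirected. The delocalised dianion may add sluggishly to the amide, the second deprotonation may partly occur on the pyrone ring, or excess amide base may degrade the N-methoxy-N-methylamide.

Fallback: an aldol–oxidation sequence with a far more reactive electrophile. Setting out from 3, iBu2AlH (THF, −78 °C) gives 3,5-bis(benzyloxy)-4-methoxybenzaldehyde F4. The dianion of 6 adds to F4 to give 6-[3-(benzyloxy)-4-[3,5-bis(benzyloxy)-4-methoxyphenyl]-4-hydroxy-2-oxobutyl]-4-methoxy-2H-pyran-2-one F5, a diastereomer mixture whose two centres are lost again. Dess–Martin periodinane oxidises F5 to the diketone, returning to the route at 7.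

**Step 6.** Low conversion is the main risk, because the chelated 5-hydroxyl is a weak nucleophile toward persulfate and the tribenzyl ether is poorly soluble in aqueous alkali. Ring C may also suffer alkaline cleavage on long exposure, and overlong acid hydrolysis invites benzyl loss or Wessely–Moser isomerisation. Partial conversion with recovery of 10 is to be expected for this reaction class.

Fallback: C8 is functionalised by halogenation and boron chemistry instead. Setting out from 10, BnBr and K2CO3 in DMF at 80 °C cap the 5-hydroxyl to give 3,5-bis(benzyloxy)-2-[3,5-bis(benzyloxy)-4-methoxyphenyl]-7-methoxy-4H-chromen-4-one F6. With O5 alkylated, iodination of 5,7-dialkoxyflavones goes to C8, so I2 and AgO2CCF3 in CH2Cl2 should give 3,5-bis(benzyloxy)-2-[3,5-bis(benzyloxy)-4-methoxyphenyl]-8-iodo-7-methoxy-4H-chromen-4-one F7. Miyaura borylation (B2pin2, Pd(dppf)Cl2, KOAc, dioxane, 90 °C) gives 3,5-bis(benzyloxy)-2-[3,5-bis(benzyloxy)-4-methoxyphenyl]-7-methoxy-8-(4,4,5,5-tetramethyl-1,3,2-dioxaborolan-2-yl)-4H-chromen-4-one F8. Oxidation with NaBO3·4H2O in aq. THF gives 3,5-bis(benzyloxy)-2-[3,5-bis(benzyloxy)-4-methoxyphenyl]-8-hydroxy-7-methoxy-4H-chromen-4-one F9. Hydrogenolysis of F9 (H2, Pd/C) removes all four benzyl groups and comes back to the route at 13.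

**Step 3.** The condensation may stall or self-condense. Product 6 quenches lithiated 4, free base can enolise ester 5, and a second acylation of the product anion is possible.

Fallback: aldol addition followed by oxidation. Setting out from 4, its lithio derivative (LiN(iPr)2, THF, −78 °C) adds to benzyloxyacetaldehyde to give racemic 6-[3-(benzyloxy)-2-hydroxypropyl]-4-methoxy-2H-pyran-2-one F10. Dess–Martin periodinane oxidises F10 to the ketone, returning to the route at 6.

## Further compounds

F1 | step 5 | 2-(benzyloxy)-1-(2,6-dihydroxy-4-methoxyphenyl)ethan-1-one | COc1cc(O)c(C(=O)COCc2ccccc2)c(O)c1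
F2 | step 5 | 3,5-bis(benzyloxy)-4-methoxybenzoic acid | COc1c(OCc2ccccc2)cc(C(=O)O)cc1OCc1ccccc1
F3 | step 5 | 3,5-bis(benzyloxy)-4-methoxybenzoyl chloride | COc1c(OCc2ccccc2)cc(C(=O)Cl)cc1OCc1ccccc1
F4 | step 4 | 3,5-bis(benzyloxy)-4-methoxybenzaldehyde | COc1c(OCc2ccccc2)cc(C=O)cc1OCc1ccccc1
F5 | step 4 | 6-[3-(benzyloxy)-4-[3,5-bis(benzyloxy)-4-methoxyphenyl]-4-hydroxy-2-oxobutyl]-4-methoxy-2H-pyran-2-one (mixture of diastereomers) | COc1cc(CC(=O)C(OCc2ccccc2)C(O)c2cc(OCc3ccccc3)c(OC)c(OCc3ccccc3)c2)oc(=O)c1
F6 | step 6 | 3,5-bis(benzyloxy)-2-[3,5-bis(benzyloxy)-4-methoxyphenyl]-7-methoxy-4H-chromen-4-one | COc1cc(OCc2ccccc2)c2c(=O)c(OCc3ccccc3)c(-c3cc(OCc4ccccc4)c(OC)c(OCc4ccccc4)c3)oc2c1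
F7 | step 6 | 3,5-bis(benzyloxy)-2-[3,5-bis(benzyloxy)-4-methoxyphenyl]-8-iodo-7-methoxy-4H-chromen-4-one | COc1cc(OCc2ccccc2)c2c(=O)c(OCc3ccccc3)c(-c3cc(OCc4ccccc4)c(OC)c(OCc4ccccc4)c3)oc2c1I
F8 | step 6 | 3,5-bis(benzyloxy)-2-[3,5-bis(benzyloxy)-4-methoxyphenyl]-7-methoxy-8-(4,4,5,5-tetramethyl-1,3,2-dioxaborolan-2-yl)-4H-chromen-4-one | COc1cc(OCc2ccccc2)c2c(=O)c(OCc3ccccc3)c(-c3cc(OCc4ccccc4)c(OC)c(OCc4ccccc4)c3)oc2c1B1OC(C)(C)C(C)(C)O1
F9 | step 6 | 3,5-bis(benzyloxy)-2-[3,5-bis(benzyloxy)-4-methoxyphenyl]-8-hydroxy-7-methoxy-4H-chromen-4-one | COc1cc(OCc2ccccc2)c2c(=O)c(OCc3ccccc3)c(-c3cc(OCc4ccccc4)c(OC)c(OCc4ccccc4)c3)oc2c1O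
F10 | step 3 | 6-[3-(benzyloxy)-2-hydroxypropyl]-4-methoxy-2H-pyran-2-one (racemic) | COc1cc(CC(O)COCc2ccccc2)oc(=O)c1
A1 | alternative 1 | 4,7-bis(benzyloxy)-2-[3,5-bis(benzyloxy)-4-methoxyphenyl]-3-[(tert-butyldimethylsilyl)oxy]-6-methoxy-1-benzofuran | COc1cc(OCc2ccccc2)c2c(O[Si](C)(C)C(C)(C)C)c(-c3cc(OCc4ccccc4)c(OC)c(OCc4ccccc4)c3)oc2c1OCc1ccccc1
A2 | alternative 1 | 5,8-bis(benzyloxy)-2-[3,5-bis(benzyloxy)-4-methoxyphenyl]-3-bromo-7-methoxy-4H-chromen-4-one | COc1cc(OCc2ccccc2)c2c(=O)c(Br)c(-c3cc(OCc4ccccc4)c(OC)c(OCc4ccccc4)c3)oc2c1OCc1ccccc1
A3 | alternative 2 | (2E)-2-(benzyloxy)-3-[3,5-bis(benzyloxy)-4-methoxyphenyl]-1-(3,6-dihydroxy-2,4-dimethoxyphenyl)-3-hydroxyprop-2-en-1-one | COc1cc(O)c(C(=O)/C(OCc2ccccc2)=C(\O)c2cc(OCc3ccccc3)c(OC)c(OCc3ccccc3)c2)c(OC)c1O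
A4 | alternative 2 | 3-(benzyloxy)-2-[3,5-bis(benzyloxy)-4-methoxyphenyl]-7-methoxy-4H-chromene-4,5,8-trione | COC1=CC(=O)C2=C(C1=O)OC(c1cc(OCc3ccccc3)c(OC)c(OCc3ccccc3)c1)=C(OCc1ccccc1)C2=O
A5 | alternative 3 | pentacarbonyl[{5-(benzyloxy)-6-[3,5-bis(benzyloxy)-4-methoxyphenyl]-4-oxo-4H-pyran-3-yl}(methoxy)methylidene]chromium | COC(=[Cr](=C=O)(=C=O)(=C=O)(=C=O)=C=O)c1coc(-c2cc(OCc3ccccc3)c(OC)c(OCc3ccccc3)c2)c(OCc2ccccc2)c1=O
A6 | alternative 3 | methoxyacetylene | COC#C
A7 | alternative 3 | 3-(benzyloxy)-2-[3,5-bis(benzyloxy)-4-methoxyphenyl]-8-hydroxy-5,7-dimethoxy-4H-chromen-4-one | COc1cc(OC)c2c(=O)c(OCc3ccccc3)c(-c3cc(OCc4ccccc4)c(OC)c(OCc4ccccc4)c3)oc2c1O
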